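**Plan**
Cuts: (a) the three phenolic O–Si bonds of a tris-silyl ether; (b) C2–C1' (ring C to ring B), back to a 4H-chromen-4-one and an arylboronic acid; (c) C6–C1'' (ring A to side chain), back to a 6-iodochromone and a linear allylboronate; (d) the C5''=C6''/C7''–OH unit, back to the distal alkene of geranyl acetate.
Enabling feature: at the chromone oxidation level, ring C holds the vinylogous ester O1–C2=C3–C4=O. Its C2 is an unsubstituted β-carbon, so an aryl–rhodium species can add there, and the helper (the C2=C3 unsaturation) is used up in the same event.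
Forward order: rings A and C are bought together as 5,7-dihydroxychromone; the C10 chain (two steps from geranyl acetate) is joined at C6; ring B is joined last at C2; the silyl groups then come off under buffered fluoride.
Stereochemistry: 2''E is carried over from geranyl acetate and 5''E comes from a selenoxide syn-elimination. The only stereocentre, C2 (S), is set by the chiral bisphosphine on rhodium during the ring B union, and only a near-neutral desilylation follows.

Key step: step 9

Assumption: the (S)-configured biaryl bisphosphine is taken to deliver the aryl group to the Re face of C2, by transfer of the quadrant model that holds for 2-cyclohexenone ((S)-ligand gives (S)-3-arylcyclohexanone, which maps onto (2S) here).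

Step 1
Reactants: 1 geranyl acetate [(2E)-3,7-dimethylocta-2,6-dien-1-yl acetate]
Product: 4 (2E,5E)-7-hydroxy-3,7-dimethylocta-2,5-dien-1-yl acetate, via hydroxy selenide 2 (not isolated), via selenoxide 3 (not isolated)
Conditions: PhSeCl (1.0 equiv), MeCN/H2O (5:1), rt; NaHCO3; then 30% H2O2, THF, 0 °C to rt
Reagents that add atoms: water, O; benzeneselenenyl chloride, Cl[Se]c1ccccc1 (PhSe group of 2 and 3 only); hydrogen peroxide, OO (selenoxide oxygen of 3 only)
Why: Electrophilic hydroxyselenation followed by selenoxide syn-elimination: the selenium electrophile picks the electron-richer distal alkene (the 2,3-alkene is deactivated by the allylic acetoxy group), water opens the seleniranium ion at the tertiary carbon in the Markovnikov sense, and the selenoxide can eliminate only towards C5, which should give the (E)-alkene while the racemic centres of 2 and 3 vanish.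

Step 2
Reactants: 4 (2E,5E)-7-hydroxy-3,7-dimethylocta-2,5-dien-1-yl acetate
Product: 5 (3E,6E)-2,6-dimethyl-8-(4,4,5,5-tetramethyl-1,3,2-dioxaborolan-2-yl)octa-3,6-dien-2-ol
Conditions: B2pin2 (1.1 equiv), Pd2(dba)3 (2.5 mol %), DMSO, 50 °C
Reagents that add atoms: bis(pinacolato)diboron, CC1(C)OB(OC1(C)C)B1OC(C)(C)C(C)(C)O1
Why: Miyaura-type allylic borylation: zerovalent palladium ionises only the primary allylic acetate (the free tertiary allylic alcohol is no leaving group), and boryl transfer to the less hindered terminus of the π-allyl complex should give the linear boronate with the (E)-trisubstituted alkene kept, because syn/anti exchange would need a tertiary σ-allyl species.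

Step 3
Reactants: 6 5,7-dihydroxy-4H-chromen-4-one
Product: 7 5-hydroxy-7-(triisopropylsilyloxy)-4H-chromen-4-one
Conditions: TIPSCl (1.05 equiv), imidazole (2 equiv), DMF, 0 °C to rt
Reagents that add atoms: triisopropylsilyl chloride, CC(C)[Si](Cl)(C(C)C)C(C)C
Why: Chemoselective phenol silylation: 7-OH is the more acidic and unhindered phenol, whereas 5-OH is locked in a hydrogen bond to the C4 carbonyl oxygen and should stay free.

Step 4
Reactants: 7 5-hydroxy-7-(triisopropylsilyloxy)-4H-chromen-4-one
Product: 8 5-hydroxy-6-iodo-7-(triisopropylsilyloxy)-4H-chromen-4-one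
Conditions: BnMe3N·ICl2 (1.05 equiv), CaCO3, CH2Cl2/MeOH, rt, dark
Reagents that add atoms: benzyltrimethylammonium dichloroiodate, C[N+](C)(C)Cc1ccccc1.Cl[I-]Cl
Why: Electrophilic aromatic iodination: with 7-O capped and the chelated 5-OH free, substitution should go to C6 (ortho to 5-OH) rather than C8, as is established for 5-hydroxy-7-alkoxyflavones, and CaCO3 takes up the HCl so that the silyl ether persists.

Step 5
Reactants: 8 5-hydroxy-6-iodo-7-(triisopropylsilyloxy)-4H-chromen-4-one; 5 (3E,6E)-2,6-dimethyl-8-(4,4,5,5-tetramethyl-1,3,2-dioxaborolan-2-yl)octa-3,6-dien-2-ol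
Product: 9 5-hydroxy-6-[(2E,5E)-7-hydroxy-3,7-dimethylocta-2,5-dien-1-yl]-7-(triisopropylsilyloxy)-4H-chromen-4-one
Conditions: 5 (1.5 equiv), PdCl2(dppf)·CH2Cl2 (5 mol %), K3PO4 (3 equiv), THF/H2O (10:1), 45 °C
Reagents that add atoms: none
Why: Suzuki–Miyaura allyl–aryl cross-coupling, precedented for prenylboronates and iodoflavonoids: oxidative addition into the C6–iodine bond, transmetalation and fast reductive elimination from the wide-bite-angle dppf complex through the primary allyl terminus should give the linear product with both (E)-alkenes intact, and the small free 5-OH keeps one flank of the reacting carbon open.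

Step 6
Reactants: 9 5-hydroxy-6-[(2E,5E)-7-hydroxy-3,7-dimethylocta-2,5-dien-1-yl]-7-(triisopropylsilyloxy)-4H-chromen-4-one
Product: 10 5-(tert-butyldimethylsilyloxy)-6-[(2E,5E)-7-hydroxy-3,7-dimethylocta-2,5-dien-1-yl]-7-(triisopropylsilyloxy)-4H-chromen-4-one
Conditions: TBSCl (1.5 equiv), imidazole (3 equiv), DMAP (10 mol %), DMF, 40 °C
Reagents that add atoms: tert-butyldimethylsilyl chloride, CC(C)(C)[Si](C)(C)Cl
Why: Chemoselective phenol silylation: TBSCl/imidazole should silylate the chelated 5-OH on gentle warming but does not touch a tertiary alcohol, and capping 5-OH prevents an acetylacetonate-like O4/O5 chelate from tying up rhodium in step 9.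

Step 7
Reactants: 11 4-bromo-2-methoxyphenol
Product: 12 (4-bromo-2-methoxyphenoxy)(tert-butyl)dimethylsilane
Conditions: TBSCl (1.1 equiv), imidazole (2 equiv), DMF, rt
Reagents that add atoms: tert-butyldimethylsilyl chloride, CC(C)(C)[Si](C)(C)Cl
Why: Standard phenol silylation that removes the acidic proton before the lithiation and gives ring B the same fluoride-labile protection as ring A.

Step 8
Reactants: 12 (4-bromo-2-methoxyphenoxy)(tert-butyl)dimethylsilane
Product: 15 [4-(tert-butyldimethylsilyloxy)-3-methoxyphenyl]boronic acid, via aryllithium 13 (not isolated), via lithium borate 14 (not isolated)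
Conditions: n-BuLi (1.05 equiv), THF, −78 °C; B(OiPr)3 (1.5 equiv), −78 °C to rt; 1 M HCl, 0 °C
Reagents that add atoms: n-butyllithium, [Li]CCCC (Li of 13 and 14 only); triisopropyl borate, CC(C)OB(OC(C)C)OC(C)C; water, O
Why: Bromine–lithium exchange, electrophilic borylation and hydrolysis: the exchange is fast at −78 °C, the para-silyloxy group cannot migrate to the carbanion, and brief cold dilute acid frees the boronic acid without cleaving the aryl silyl ether.

Step 9
Reactants: 10 5-(tert-butyldimethylsilyloxy)-6-[(2E,5E)-7-hydroxy-3,7-dimethylocta-2,5-dien-1-yl]-7-(triisopropylsilyloxy)-4H-chromen-4-one; 15 [4-(tert-butyldimethylsilyloxy)-3-methoxyphenyl]boronic acid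
Product: 16 (2S)-5-(tert-butyldimethylsilyloxy)-2-[4-(tert-butyldimethylsilyloxy)-3-methoxyphenyl]-6-[(2E,5E)-7-hydroxy-3,7-dimethylocta-2,5-dien-1-yl]-7-(triisopropylsilyloxy)chroman-4-one
Conditions: 15 (2 equiv), [RhCl(C2H4)2]2 (2.5 mol %), (S)-MeO-F12-BIPHEP [(S)-6,6'-dimethoxybiphenyl-2,2'-diylbis(bis(3,4,5-trifluorophenyl)phosphine), 5.5 mol %], KOH (10 mol %), toluene/H2O (20:1), 25 °C
Reagents that add atoms: none
Why: Hayashi–Miyaura reaction (rhodium-catalysed asymmetric 1,4-addition of an arylboronic acid to a cyclic enone), with direct precedent on 4H-chromen-4-ones: transmetalation of 15 to the hydroxorhodium–bisphosphine complex gives an arylrhodium species, the C2=C3 bond of 10 binds and inserts into the Rh–aryl bond with C–C formation at C2, and water protonates the oxa-π-allyl rhodium enolate at C3 and regenerates the hydroxo complex. No ring is closed, since rings A and C are already in place and ring B is attached as a whole. The new stereocentre C2 is controlled by the ligand alone: the (S)-biaryl backbone blocks the quadrant that the benzo ring of 10 would occupy on Si-face binding, so aryl transfer should occur on the Re face and give (2S). Chemoselectivity rests on the substrate, because only C2=C3 is conjugated to a carbonyl group and unsubstituted at its β-carbon, so the unactivated tri- and disubstituted alkenes of the side chain should not insert and the free tertiary alcohol is a spectator in the aqueous medium. The peri 5-OTBS group shields C4=O against a second, 1,2-addition, the O-silyl groups donate less than O-alkyl groups and keep the enone electrophilic, and the electron-poor ligand allows room temperature, where β-elimination of the ring A aryloxide from the enolate (ring opening and loss of configuration) should not compete with protonation.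

Step 10
Reactants: 16 (2S)-5-(tert-butyldimethylsilyloxy)-2-[4-(tert-butyldimethylsilyloxy)-3-methoxyphenyl]-6-[(2E,5E)-7-hydroxy-3,7-dimethylocta-2,5-dien-1-yl]-7-(triisopropylsilyloxy)chroman-4-one
Product: 17 tomentodiplacone B [(2S)-5,7-dihydroxy-2-(4-hydroxy-3-methoxyphenyl)-6-[(2E,5E)-7-hydroxy-3,7-dimethylocta-2,5-dien-1-yl]chroman-4-one]
Conditions: TBAF (3.5 equiv), AcOH (4 equiv), THF, 0 °C
Reagents that add atoms: none
Why: Fluoride-mediated desilylation of aryl silyl ethers: the three phenolic Si–O bonds should cleave fast at 0 °C, and the acetic acid buffer keeps phenoxide from building up (no retro-oxa-Michael opening of ring C, so C2 stays (S)) while being too weak to ionise the tertiary allylic alcohol.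

**Compound list**
1 | geranyl acetate, (2E)-3,7-dimethylocta-2,6-dien-1-yl acetate | CC(=O)OC/C=C(\C)CCC=C(C)C | starting material
2 | (2E)-7-hydroxy-3,7-dimethyl-6-(phenylselanyl)oct-2-en-1-yl acetate, racemic, not isolated | CC(=O)OC/C=C(\C)CCC([Se]c1ccccc1)C(C)(C)O | intermediate
3 | (2E)-7-hydroxy-3,7-dimethyl-6-(phenylseleninyl)oct-2-en-1-yl acetate, racemic diastereomer mixture, not isolated | CC(=O)OC/C=C(\C)CCC([Se](=O)c1ccccc1)C(C)(C)O | intermediate
4 | (2E,5E)-7-hydroxy-3,7-dimethylocta-2,5-dien-1-yl acetate | CC(=O)OC/C=C(\C)C/C=C/C(C)(C)O | intermediate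
5 | (3E,6E)-2,6-dimethyl-8-(4,4,5,5-tetramethyl-1,3,2-dioxaborolan-2-yl)octa-3,6-dien-2-ol | CC1(C)OB(C/C=C(\C)C/C=C/C(C)(C)O)OC1(C)C | intermediate
6 | 5,7-dihydroxy-4H-chromen-4-one | O=c1ccoc2cc(O)cc(O)c12 | starting material
7 | 5-hydroxy-7-(triisopropylsilyloxy)-4H-chromen-4-one | O=c1ccoc2cc(O[Si](C(C)C)(C(C)C)C(C)C)cc(O)c12 | intermediate
8 | 5-hydroxy-6-iodo-7-(triisopropylsilyloxy)-4H-chromen-4-one | Ic1c(O)c2c(cc1O[Si](C(C)C)(C(C)C)C(C)C)occc2=O | intermediate
9 | 5-hydroxy-6-[(2E,5E)-7-hydroxy-3,7-dimethylocta-2,5-dien-1-yl]-7-(triisopropylsilyloxy)-4H-chromen-4-one | O=c1ccoc2cc(O[Si](C(C)C)(C(C)C)C(C)C)c(C/C=C(\C)C/C=C/C(C)(C)O)c(O)c12 | intermediate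
10 | 5-(tert-butyldimethylsilyloxy)-6-[(2E,5E)-7-hydroxy-3,7-dimethylocta-2,5-dien-1-yl]-7-(triisopropylsilyloxy)-4H-chromen-4-one | O=c1ccoc2cc(O[Si](C(C)C)(C(C)C)C(C)C)c(C/C=C(\C)C/C=C/C(C)(C)O)c(O[Si](C)(C)C(C)(C)C)c12 | intermediate
11 | 4-bromo-2-methoxyphenol | COc1cc(Br)ccc1O | starting material
12 | (4-bromo-2-methoxyphenoxy)(tert-butyl)dimethylsilane | COc1cc(Br)ccc1O[Si](C)(C)C(C)(C)C | intermediate
13 | [4-(tert-butyldimethylsilyloxy)-3-methoxyphenyl]lithium, not isolated | COc1cc([Li])ccc1O[Si](C)(C)C(C)(C)C | intermediate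
14 | lithium [4-(tert-butyldimethylsilyloxy)-3-methoxyphenyl]triisopropoxyborate, not isolated | [Li+].COc1cc([B-](OC(C)C)(OC(C)C)OC(C)C)ccc1O[Si](C)(C)C(C)(C)C | intermediate
15 | [4-(tert-butyldimethylsilyloxy)-3-methoxyphenyl]boronic acid | COc1cc(B(O)O)ccc1O[Si](C)(C)C(C)(C)C | intermediate
16 | (2S)-5-(tert-butyldimethylsilyloxy)-2-[4-(tert-butyldimethylsilyloxy)-3-methoxyphenyl]-6-[(2E,5E)-7-hydroxy-3,7-dimethylocta-2,5-dien-1-yl]-7-(triisopropylsilyloxy)chroman-4-one | COc1cc([C@@H]2CC(=O)c3c(cc(O[Si](C(C)C)(C(C)C)C(C)C)c(C/C=C(\C)C/C=C/C(C)(C)O)c3O[Si](C)(C)C(C)(C)C)O2)ccc1O[Si](C)(C)C(C)(C)C | intermediate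
17 | tomentodiplacone B | COc1cc([C@@H]2CC(=O)c3c(cc(O)c(C/C=C(\C)C/C=C/C(C)(C)O)c3O)O2)ccc1O | target

**Step count**
Total steps: 10.
Longest linear sequence: 6 steps (1 → 4 → 5 → 9 → 10 → 16 → 17, and equally 6 → 7 → 8 → 9 → 10 → 16 → 17).

**Steps most likely to fail**

Risk 1 (step 9).
- What may go wrong: slow insertion of the electron-rich, doubly O-silylated enone may let protodeboronation of the electron-rich boronic acid and hydrolytic loss of the 5-O-silyl group take over. Reversible opening of ring C at the enolate stage may also erode the enantiomeric purity.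
- The fallback sets out from 10 and 15 and comes back at 16. The union is run without asymmetric induction, using the more reactive achiral complex [Rh(OH)(cod)]2 in dioxane/H2O at 50 °C, to give the racemic protected flavanone F1.
- The configuration is then taken from a kinetic resolution by Noyori–Ikariya asymmetric transfer hydrogenation (Cp*RhCl[(R,R)-TsDPEN], HCO2H/Et3N, EtOAc, rt). The (2R)-ketone should be reduced to the cis-configured (2R,4R)-flavan-4-ol F2, while the (2S)-ketone 16 stays behind and is separated by chromatography.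

Risk 2 (step 5).
- What may go wrong: transmetalation at the doubly ortho-flanked arylpalladium centre may be slow. Coupling through the tertiary allyl terminus, migration of the skipped diene into conjugation, protodeboronation of 5 and base-induced loss of the 7-O-silyl group could then compete.
- The fallback sets out from 8 and 4 (5 is bypassed) and comes back at 9, with the polarity of the partners reversed and no base present. Iodide 8 is stannylated (hexamethylditin, Pd(PPh3)4, toluene, 100 °C) to 5-hydroxy-7-(triisopropylsilyloxy)-6-(trimethylstannyl)-4H-chromen-4-one F3.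
- This stannane is joined to allylic acetate 4 in a Stille coupling of the allylic acetate type (Pd2(dba)3, LiCl, DMF, rt to 40 °C). The π-allyl complex formed by ionisation of the acetate takes up the aryl group at its primary terminus with retention of the alkene geometry, giving 9.

Risk 3 (step 2).
- What may go wrong: the π-allylpalladium intermediate carries doubly allylic hydrogens at C4 and may lose one (elimination to a conjugated triene). It may also be intercepted by the product boronate (allyl–allyl homocoupling) or lose its (E)-geometry.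
- The fallback sets out from 4 and comes back at 9, and it makes the allyl nucleophile without any π-allyl metal species. Methanolysis (K2CO3, MeOH, rt) gives (2E,5E)-3,7-dimethylocta-2,5-diene-1,7-diol F4.
- Corey–Kim chlorination (NCS, Me2S, CH2Cl2, −40 to 0 °C) converts only the primary allylic alcohol into (3E,6E)-8-chloro-2,6-dimethylocta-3,6-dien-2-ol F5. SN2 displacement with Bu3SnLi (2.2 equiv, THF, −78 °C) then gives (3E,6E)-2,6-dimethyl-8-(tributylstannyl)octa-3,6-dien-2-ol F6.
- A neutral Stille coupling of this stannane with iodide 8 (Pd2(dba)3, AsPh3, DMF, 60 °C) delivers 9.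

**Further compounds**
F1 | step 9 | racemic 5-(tert-butyldimethylsilyloxy)-2-[4-(tert-butyldimethylsilyloxy)-3-methoxyphenyl]-6-[(2E,5E)-7-hydroxy-3,7-dimethylocta-2,5-dien-1-yl]-7-(triisopropylsilyloxy)chroman-4-one | COc1cc(C2CC(=O)c3c(cc(O[Si](C(C)C)(C(C)C)C(C)C)c(C/C=C(\C)C/C=C/C(C)(C)O)c3O[Si](C)(C)C(C)(C)C)O2)ccc1O[Si](C)(C)C(C)(C)C
F2 | step 9 | (2R,4R)-5-(tert-butyldimethylsilyloxy)-2-[4-(tert-butyldimethylsilyloxy)-3-methoxyphenyl]-6-[(2E,5E)-7-hydroxy-3,7-dimethylocta-2,5-dien-1-yl]-7-(triisopropylsilyloxy)chroman-4-ol | COc1cc([C@H]2C[C@@H](O)c3c(cc(O[Si](C(C)C)(C(C)C)C(C)C)c(C/C=C(\C)C/C=C/C(C)(C)O)c3O[Si](C)(C)C(C)(C)C)O2)ccc1O[Si](C)(C)C(C)(C)C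
F3 | step 5 | 5-hydroxy-7-(triisopropylsilyloxy)-6-(trimethylstannyl)-4H-chromen-4-one | C[Sn](C)(C)c1c(O)c2c(cc1O[Si](C(C)C)(C(C)C)C(C)C)occc2=O
F4 | step 2 | (2E,5E)-3,7-dimethylocta-2,5-diene-1,7-diol | OC/C=C(\C)C/C=C/C(C)(C)O
F5 | step 2 | (3E,6E)-8-chloro-2,6-dimethylocta-3,6-dien-2-ol | ClC/C=C(\C)C/C=C/C(C)(C)O
F6 | step 2 | (3E,6E)-2,6-dimethyl-8-(tributylstannyl)octa-3,6-dien-2-ol | CCCC[Sn](CCCC)(CCCC)C/C=C(\C)C/C=C/C(C)(C)O
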